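**Retrosynthetic overview**
1. Target 34 ⇒ Lewis-acid (5+2) annulation of hydroxyquinone aldehyde 17 (C8′–C9′–C11′–C12′–C13′) with the terminal vinyl group of labdane acid 33; the bicyclo[3.2.1]octane is closed last.
2. 17 ⇒ oxidative ring contraction (1,2-aryl shift; ring B six → five, C7′ extruded as CHO) of the 6,7-alkene 14 ⇐ tricycle 13 ⇐ proton-initiated polyene bicyclisation of homogeranylarene 12.
3. 12 ⇒ B-alkyl Suzuki coupling of aryl bromide 6 (from p-benzoquinone) with triene 10 (5-bromo-2-methylpent-2-ene, acetylide, Me3Al, vinyl bromide).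
4. 33 ⇒ glycol cleavage/oxidation of diol 31 ⇐ epoxy-alcohol-initiated, allylsilane-terminated bicyclisation of 30 (labdane rings A and B in one step) ⇐ Sharpless epoxidation of polyene 29.
5. 29 ⇒ Negishi coupling of iodide 27 (hepta-1,6-diyne, two carboaluminations) with bromide 22 (4-bromobut-1-yne, Me3SiCH2Cu, dienyl bromide 19). Ring order: arene ring C → abietane rings A/B → contraction of ring B → labdane rings A/B → bicyclo[3.2.1]octane.

Assumption: the SMILES is taken as drawn (carboxyl-bearing C4 is R, i.e. the 18-oic, 4-epi-communic series; CHO on the contracted ring α); labdane atoms are C1–C20, atoms of the rearranged abietane half carry a prime.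

**Route**

Step 1
Reactants: 1 p-benzoquinone
Product: 2 benzene-1,2,4-triyl triacetate
Conditions: Ac2O, H2SO4 (cat.), 45 °C
Reagents that add atoms: acetic anhydride CC(=O)OC(C)=O
Why: Thiele–Winter acetoxylation: acid-catalysed conjugate addition of acetate to the quinone, then enolisation and O-acetylation, gives the 1,2,4-trioxygenated arene.

Step 2
Reactants: 2 benzene-1,2,4-triyl triacetate
Product: 3 1,2,4-trimethoxybenzene
Conditions: NaOH (aq), Me2SO4, Na2S2O4 (cat.), MeOH, 0 °C → rt, N2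
Reagents that add atoms: dimethyl sulfate COS(=O)(=O)OC
Why: one-pot saponification and Williamson O-methylation of the air-sensitive triol under reducing conditions.

Step 3
Reactants: 3 1,2,4-trimethoxybenzene
Product: 5 1,2,4-trimethoxy-3-(propan-2-yl)benzene, via benzylic carbinol 4 (not isolated)
Conditions: n-BuLi, TMEDA, THF, 0 °C; acetone, −78 °C → rt; then Et3SiH, CF3CO2H, CH2Cl2, 0 °C
Reagents that add atoms: acetone CC(C)=O
Why: directed ortho-lithiation at C3 (flanked by two methoxy groups), addition to acetone, then ionic hydrogenation of the benzylic cation.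

Step 4
Reactants: 5 1,2,4-trimethoxy-3-(propan-2-yl)benzene
Product: 6 1-bromo-2,4,5-trimethoxy-3-(propan-2-yl)benzene
Conditions: NBS, MeCN, 0 °C → rt
Reagents that add atoms: N-bromosuccinimide O=C1CCC(=O)N1Br
Why: electrophilic aromatic bromination at the position para to one methoxy group and ortho to another, the site brominated in 1,2,4-trimethoxybenzene itself.

Step 5
Reactants: 7 5-bromo-2-methylpent-2-ene
Product: 8 6-methylhept-5-en-1-yne
Conditions: HC≡CLi·H2N(CH2)2NH2, DMSO, 10 °C → rt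
Reagents that add atoms: lithium acetylide (LiC≡CH, ethylenediamine complex) [Li]C#C
Why: SN2 alkylation of the acetylide by the primary homoallylic bromide.

Step 6
Reactants: 8 6-methylhept-5-en-1-yne
Product: 10 (3E)-4,8-dimethylnona-1,3,7-triene, via alkenylalane 9 (not isolated)
Conditions: Me3Al, Cp2ZrCl2 (20 mol %), CH2Cl2, 0 °C → rt; then CH2=CHBr, ZnCl2, Pd(PPh3)4 (3 mol %), THF, rt
Reagents that add atoms: trimethylaluminium (Me3Al) C[Al](C)C; vinyl bromide C=CBr
Why: Negishi zirconium-catalysed syn-carboalumination (methyl to the internal carbon) fixes the E trisubstituted alkene, and the alkenylalane is coupled with vinyl bromide (palladium-catalysed Negishi coupling) with retention.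

Step 7
Reactants: 10 (3E)-4,8-dimethylnona-1,3,7-triene; 6 1-bromo-2,4,5-trimethoxy-3-(propan-2-yl)benzene
Product: 12 1-[(3E)-4,8-dimethylnona-3,7-dien-1-yl]-2,4,5-trimethoxy-3-(propan-2-yl)benzene, via B-alkyl-9-BBN 11 (not isolated)
Conditions: 9-BBN, THF, 0 °C → rt; then 6, Pd(OAc)2 (5 mol %), SPhos, K3PO4 (aq), THF/DMF, 60 °C
Reagents that add atoms: none
Why: 9-BBN hydroborates only the monosubstituted terminal alkene (boron at the terminus), and B-alkyl Suzuki–Miyaura coupling joins the chain to the arene.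

Step 8
Reactants: 12 1-[(3E)-4,8-dimethylnona-3,7-dien-1-yl]-2,4,5-trimethoxy-3-(propan-2-yl)benzene
Product: 13 (4aS,10aS)-5,6,8-trimethoxy-1,1,4a-trimethyl-7-(propan-2-yl)-1,2,3,4,4a,9,10,10a-octahydrophenanthrene (11,12,14-trimethoxyabieta-8,11,13-triene)
Conditions: (R)-2-(2-fluorobenzyloxy)-2′-hydroxy-1,1′-binaphthyl·SnCl4 (1.5 equiv), toluene, −78 °C; then CF3CO2H, SnCl4, i-PrNO2, −78 °C
Reagents that add atoms: none
Why: enantioselective proton-initiated polyene (cation–olefin) bicyclisation with a Lewis-acid-assisted chiral Brønsted acid (Yamamoto–Ishihara type): the chiral proton source selects one face of the terminal alkene, the chair–chair fold of the E alkene gives the trans fusion (5′α-H, 10′β-Me), and the arene closes ring B at its only free ortho position; the second stage completes any monocyclised material.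

Step 9
Reactants: 13 11,12,14-trimethoxyabieta-8,11,13-triene
Product: 14 (4aS,10aS)-5,6,8-trimethoxy-1,1,4a-trimethyl-7-(propan-2-yl)-1,2,3,4,4a,10a-hexahydrophenanthrene (the 6′,7′-alkene)
Conditions: DDQ, 1,4-dioxane, 100 °C
Reagents that add atoms: none
Why: DDQ dehydrogenation: hydride abstraction from benzylic C7′ (ortho and para to methoxy groups) and loss of H6′ gives the styrene; no stereocentre is touched.

Step 10
Reactants: 14 the 6′,7′-alkene
Product: 15 (4bS,8aS,9R)-9-(dimethoxymethyl)-1,3,4-trimethoxy-4b,8,8-trimethyl-2-(propan-2-yl)-4b,5,6,7,8,8a-hexahydro-9H-fluorene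
Conditions: PhI(OH)OTs, MeOH/HC(OMe)3, 0 °C → rt
Reagents that add atoms: methanol CO
Why: hypervalent (trivalent) iodine oxidative ring contraction of a 1,2-dihydronaphthalene to an indane acetal: the iodane adds to C6′ from the α-face (the β-face is blocked by the axial C4′ and C10′ methyls) and methanol to benzylic C7′, then aryl carbon C8′ shifts from C7′ to C6′ anti to the departing iodobenzene (1,2-aryl shift, inversion at C6′) and the oxocarbenium ion is trapped as the acetal, so the new stereocentre carries the future CHO α (9R), trans to C4′.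

Step 11
Reactants: 15 the ring-contracted acetal
Product: 17 (4bS,8aS,9R)-3-hydroxy-4b,8,8-trimethyl-1,4-dioxo-2-(propan-2-yl)-4,4b,5,6,7,8,8a,9-octahydro-1H-fluorene-9-carbaldehyde (taiwaniaquinone A skeleton), via hydroxyhydroquinone 16 (not isolated)
Conditions: BBr3, CH2Cl2, −78 → 0 °C; then NaHCO3 (aq), air, EtOAc, rt
Reagents that add atoms: water O
Why: BBr3 ether cleavage of the three aryl methyl ethers and the acetal (hydrolysed on work-up), then autoxidation of the 1,2,4-trihydroxyarene to the 2-hydroxy-1,4-benzoquinone; the α-CHO epimer is also the thermodynamic one.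

Step 12
Reactants: 18 3-methylpenta-1,4-dien-3-ol
Product: 19 (3E)-5-bromo-3-methylpenta-1,3-diene
Conditions: PBr3, pyridine (cat.), Et2O, −10 °C
Reagents that add atoms: phosphorus tribromide BrP(Br)Br
Why: allylic bromination with 1,3-transposition (SN2′) of the tertiary bis-allylic alcohol to the conjugated primary bromide, E isomer favoured (minor Z removed on AgNO3-impregnated silica).

Step 13
Reactants: 20 4-bromobut-1-yne; 19 (3E)-5-bromo-3-methylpenta-1,3-diene
Product: 22 [(2Z,5E)-2-(2-bromoethyl)-6-methylocta-2,5,7-trien-1-yl]trimethylsilane, via alkenylcopper 21 (not isolated)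
Conditions: Me3SiCH2MgCl, CuBr·SMe2, Et2O/Me2S, −40 °C; 20, −20 → 0 °C; then 19, P(OEt)3, −30 °C → rt
Reagents that add atoms: (trimethylsilyl)methylmagnesium chloride (Me3SiCH2MgCl) C[Si](C)(C)C[Mg]Cl
Why: Normant syn-carbocupration of the terminal alkyne (CH2SiMe3 to the internal carbon, copper to the terminus, cis), then SN2 allylation of the alkenylcopper with retention, gives the Z allylsilane; the two ends of the 3-methylpentadienyl unit are equivalent, so no regiochemical issue arises.

Step 14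
Reactants: 23 hepta-1,6-diyne
Product: 25 (2E)-3-methyloct-2-en-7-yn-1-ol, via alkenylalane 24 (not isolated)
Conditions: 23 (3 equiv), Me3Al, Cp2ZrCl2 (20 mol %), CH2Cl2, rt; evaporate; n-BuLi, THF, −78 °C; (CH2O)n, rt; HCl (aq)
Reagents that add atoms: trimethylaluminium (Me3Al) C[Al](C)C; paraformaldehyde C=O
Why: Negishi carboalumination of one alkyne (diyne in excess, removed by evaporation) and hydroxymethylation of the alanate with formaldehyde give the E allylic alcohol.

Step 15
Reactants: 25 (2E)-3-methyloct-2-en-7-yn-1-ol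
Product: 27 (2E,7E)-8-iodo-3,7-dimethylocta-2,7-dien-1-ol, via alkenylalane 26 (not isolated)
Conditions: Me3Al (3 equiv), Cp2ZrCl2 (25 mol %), CH2Cl2, rt; then I2, THF, −30 → 0 °C; HCl (aq)
Reagents that add atoms: trimethylaluminium (Me3Al) C[Al](C)C; iodine II
Why: second Negishi carboalumination (the alcohol is carried as its aluminium alkoxide) and iodinolysis with retention give the E alkenyl iodide.

Step 16
Reactants: 22 the allylsilane bromide; 27 (2E,7E)-8-iodo-3,7-dimethylocta-2,7-dien-1-ol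
Product: 29 (2E,7E,11Z,14E)-3,7,15-trimethyl-11-[(trimethylsilyl)methyl]heptadeca-2,7,11,14,16-pentaen-1-ol, via alkylzinc bromide 28 (not isolated)
Conditions: Zn, LiCl, THF, 45 °C; then 27, Pd(OAc)2 (3 mol %), SPhos, THF, rt
Reagents that add atoms: none
Why: LiCl-mediated zinc insertion into the primary bromide and palladium-catalysed alkyl–alkenyl Negishi coupling with retention of alkene geometry; the free hydroxyl is tolerated.

Step 17
Reactants: 29 the pentaenol
Product: 30 [(2R,3R)-3-methyl-3-{(4E,8Z,11E)-4,12-dimethyl-8-[(trimethylsilyl)methyl]tetradeca-4,8,11,13-tetraen-1-yl}oxiran-2-yl]methanol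
Conditions: Ti(OiPr)4 (10 mol %), D-(−)-diethyl tartrate (12 mol %), t-BuOOH, 4 Å MS, CH2Cl2, −20 °C
Reagents that add atoms: tert-butyl hydroperoxide CC(C)(C)OO
Why: Sharpless asymmetric epoxidation: only the allylic-alcohol alkene reacts, and the D-tartrate gives the (2R,3R)-epoxide of the E-3-methyl allylic alcohol, which sets the configuration of the future C4.

Step 18
Reactants: 30 the (2R,3R)-epoxy alcohol
Product: 31 (1S)-1-{(1R,4aR,5S,8aR)-1,4a-dimethyl-6-methylidene-5-[(2E)-3-methylpenta-2,4-dien-1-yl]decahydronaphthalen-1-yl}ethane-1,2-diol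
Conditions: MeAlCl2 (2.5 equiv), CH2Cl2, −78 °C, 1 h; KNaC4H4O6 (aq)
Reagents that add atoms: none
Why: Proposed new method: an epoxy-alcohol-initiated, allylsilane-terminated cation–olefin bicyclisation. The aluminium alkoxide formed from the CH2OH chelates the epoxide and ionises the C–O bond at the tertiary carbon (future C4). The C5=C10 alkene attacks that carbon anti to the leaving oxygen (6-exo opening with inversion, so the Sharpless-set centre fixes C4). The chair–chair fold with the bulky oxygenated arm equatorial (methyl axial) and the E alkene give 5α-H and 10β-Me. The allylsilane closes ring B at C9 with the side chain equatorial and loses Me3Si, leaving only the exocyclic C8 methylene. The diene is a bystander because the β-silyl cation collapses first. Closest known reactions are Lewis-acid cyclisations of 2,3-epoxy alcohols onto simple alkenes and the epoxide-initiated, allylsilane-terminated bicyclisations of trisubstituted (oxidosqualene-type) epoxides to drimanes.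

Step 19
Reactants: 31 the bicyclic diol
Product: 33 (1R,4aR,5S,8aR)-1,4a-dimethyl-6-methylidene-5-[(2E)-3-methylpenta-2,4-dien-1-yl]decahydronaphthalene-1-carboxylic acid (4-epi-trans-communic acid), via aldehyde 32 (not isolated)
Conditions: NaIO4, THF/H2O, 0 °C → rt; then NaClO2, NaH2PO4, 2-methylbut-2-ene, t-BuOH/H2O, rt
Reagents that add atoms: sodium chlorite (NaClO2) [Na+].[O-]Cl=O
Why: Malaprade glycol cleavage to the neopentyl aldehyde, then Pinnick oxidation; the carbinol stereocentre is destroyed and the quaternary C4 cannot epimerise.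

Step 20
Reactants: 17 the hydroxyquinone aldehyde; 33 4-epi-trans-communic acid
Product: 34 target CNP0256710.1
Conditions: BF3·OEt2 (1.2 equiv), CH2Cl2, −78 → −30 °C
Reagents that add atoms: none
Why: stepwise cationic perezone-type (5+2) annulation (as in perezone → pipitzol and the acid-promoted quinone–alkene annulations): BF3 chelates the 11′-oxo/12′-hydroxy unit so that C8′ becomes the electrophilic end of a 2-oxidopentadienyl cation; the terminal vinyl carbon C15 adds to C8′ from the α-face (anti to the angular C10′ methyl), and the allyl cation is captured at C14 by enol carbon C13′ on the same face, with the dienyl residue under the hydroxy-enone bridge (endo), which sets C8′, C13′ and C14.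

**Compound list**
1 | p-benzoquinone | O=C1C=CC(=O)C=C1 | starting material
2 | benzene-1,2,4-triyl triacetate | CC(=O)Oc1ccc(OC(C)=O)c(OC(C)=O)c1 | intermediate
3 | 1,2,4-trimethoxybenzene | COc1ccc(OC)c(OC)c1 | intermediate
4 | 2-(2,3,6-trimethoxyphenyl)propan-2-ol | COc1ccc(OC)c(C(C)(C)O)c1OC | intermediate
5 | 1,2,4-trimethoxy-3-(propan-2-yl)benzene | COc1ccc(OC)c(C(C)C)c1OC | intermediate
6 | 1-bromo-2,4,5-trimethoxy-3-(propan-2-yl)benzene | COc1cc(Br)c(OC)c(C(C)C)c1OC | intermediate
7 | 5-bromo-2-methylpent-2-ene | CC(C)=CCCBr | starting material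
8 | 6-methylhept-5-en-1-yne | CC(C)=CCCC#C | intermediate
9 | [(1E)-2,6-dimethylhepta-1,5-dien-1-yl]dimethylalumane | CC(C)=CCC/C(C)=C/[Al](C)C | intermediate
10 | (3E)-4,8-dimethylnona-1,3,7-triene | C=C/C=C(\C)CCC=C(C)C | intermediate
11 | 9-[(3E)-4,8-dimethylnona-3,7-dien-1-yl]-9-borabicyclo[3.3.1]nonane | CC(C)=CCC/C(C)=C/CCB1C2CCCC1CCC2 | intermediate
12 | 1-[(3E)-4,8-dimethylnona-3,7-dien-1-yl]-2,4,5-trimethoxy-3-(propan-2-yl)benzene | CC(C)=CCC/C(C)=C/CCc1cc(OC)c(OC)c(C(C)C)c1OC | intermediate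
13 | (4aS,10aS)-5,6,8-trimethoxy-1,1,4a-trimethyl-7-(propan-2-yl)-1,2,3,4,4a,9,10,10a-octahydrophenanthrene | COc1c(C(C)C)c(OC)c(OC)c2c1CC[C@H]1C(C)(C)CCC[C@]21C | intermediate
14 | (4aS,10aS)-5,6,8-trimethoxy-1,1,4a-trimethyl-7-(propan-2-yl)-1,2,3,4,4a,10a-hexahydrophenanthrene | COc1c(C(C)C)c(OC)c(OC)c2c1C=C[C@H]1C(C)(C)CCC[C@]21C | intermediate
15 | (4bS,8aS,9R)-9-(dimethoxymethyl)-1,3,4-trimethoxy-4b,8,8-trimethyl-2-(propan-2-yl)-4b,5,6,7,8,8a-hexahydro-9H-fluorene | COc1c(C(C)C)c(OC)c(OC)c2c1[C@H](C(OC)OC)[C@H]1C(C)(C)CCC[C@]21C | intermediate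
16 | (4bS,8aS,9R)-1,3,4-trihydroxy-4b,8,8-trimethyl-2-(propan-2-yl)-4b,5,6,7,8,8a-hexahydro-9H-fluorene-9-carbaldehyde | Oc1c(C(C)C)c(O)c(O)c2c1[C@H](C=O)[C@H]1C(C)(C)CCC[C@]21C | intermediate
17 | (4bS,8aS,9R)-3-hydroxy-4b,8,8-trimethyl-1,4-dioxo-2-(propan-2-yl)-4,4b,5,6,7,8,8a,9-octahydro-1H-fluorene-9-carbaldehyde | O=C1C(C(C)C)=C(O)C(=O)C2=C1[C@H](C=O)[C@H]1C(C)(C)CCC[C@]21C | intermediate
18 | 3-methylpenta-1,4-dien-3-ol | C=CC(C)(O)C=C | starting material
19 | (3E)-5-bromo-3-methylpenta-1,3-diene | C=C/C(C)=C/CBr | intermediate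
20 | 4-bromobut-1-yne | BrCCC#C | starting material
21 | {(1Z)-4-bromo-2-[(trimethylsilyl)methyl]but-1-en-1-yl}copper (MgBrCl complex) | BrCC/C(C[Si](C)(C)C)=C/[Cu] | intermediate
22 | [(2Z,5E)-2-(2-bromoethyl)-6-methylocta-2,5,7-trien-1-yl]trimethylsilane | BrCC/C(C[Si](C)(C)C)=C/C/C=C(\C)C=C | intermediate
23 | hepta-1,6-diyne | C#CCCCC#C | starting material
24 | dimethyl[(1E)-2-methylhept-1-en-6-yn-1-yl]alumane | C#CCCC/C(C)=C/[Al](C)C | intermediate
25 | (2E)-3-methyloct-2-en-7-yn-1-ol | OC/C=C(\C)CCCC#C | intermediate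
26 | {[(2E,7E)-8-(dimethylalumanyl)-3,7-dimethylocta-2,7-dien-1-yl]oxy}dimethylalumane | C[Al](C)OC/C=C(\C)CCC/C(C)=C/[Al](C)C | intermediate
27 | (2E,7E)-8-iodo-3,7-dimethylocta-2,7-dien-1-ol | OC/C=C(\C)CCC/C(C)=C/I | intermediate
28 | bromo{(3Z,6E)-7-methyl-3-[(trimethylsilyl)methyl]nona-3,6,8-trien-1-yl}zinc | Br[Zn]CC/C(C[Si](C)(C)C)=C/C/C=C(\C)C=C | intermediate
29 | (2E,7E,11Z,14E)-3,7,15-trimethyl-11-[(trimethylsilyl)methyl]heptadeca-2,7,11,14,16-pentaen-1-ol | OC/C=C(\C)CCC/C(C)=C/CC/C(C[Si](C)(C)C)=C/C/C=C(\C)C=C | intermediate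
30 | [(2R,3R)-3-methyl-3-{(4E,8Z,11E)-4,12-dimethyl-8-[(trimethylsilyl)methyl]tetradeca-4,8,11,13-tetraen-1-yl}oxiran-2-yl]methanol | OC[C@H]1O[C@]1(C)CCC/C(C)=C/CC/C(C[Si](C)(C)C)=C/C/C=C(\C)C=C | intermediate
31 | (1S)-1-{(1R,4aR,5S,8aR)-1,4a-dimethyl-6-methylidene-5-[(2E)-3-methylpenta-2,4-dien-1-yl]decahydronaphthalen-1-yl}ethane-1,2-diol | C=C1CC[C@@H]2[C@](C)(CCC[C@@]2(C)[C@H](O)CO)[C@H]1C/C=C(\C)C=C | intermediate
32 | (1R,4aR,5S,8aR)-1,4a-dimethyl-6-methylidene-5-[(2E)-3-methylpenta-2,4-dien-1-yl]decahydronaphthalene-1-carbaldehyde | C=C1CC[C@@H]2[C@](C)(CCC[C@@]2(C)C=O)[C@H]1C/C=C(\C)C=C | intermediate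
33 | (1R,4aR,5S,8aR)-1,4a-dimethyl-6-methylidene-5-[(2E)-3-methylpenta-2,4-dien-1-yl]decahydronaphthalene-1-carboxylic acid | C=C1CC[C@@H]2[C@](C)(CCC[C@@]2(C)C(=O)O)[C@H]1C/C=C(\C)C=C | intermediate
34 | target CNP0256710.1 | C=C1CC[C@@H]2[C@](C)(CCC[C@@]2(C)C(=O)O)[C@H]1C/C=C(\C)[C@@H]1C[C@@]23C(=O)[C@]1(C(C)C)C(=O)C(O)=C2[C@@]1(C)CCCC(C)(C)[C@@H]1[C@H]3C=O | target

**Totals**
Total steps: 20. Longest linear sequence: 10 steps (1, 2, 3, 4, 7, 8, 9, 10, 11, 20).

**Three steps most likely to fail**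

Step 18 (the new bicyclisation). Risks are a hydride shift of the opened epoxide to a ketone, the alternative chair fold, and protodesilylation. The fallback uses known chemistry: the established endo, oxidosqualene-type epoxide opening in place of the new exo mode. It sets out from 8 (with zinc reagent 28) and comes back at 32. SeO2/t-BuOOH allylic oxidation of 8 gives (2E)-2-methylhept-2-en-6-yn-1-ol F1. Me3Al/Cp2ZrCl2 carboalumination and I2 give (2E,6E)-7-iodo-2,6-dimethylhepta-2,6-dien-1-ol F2. Negishi coupling with 28 gives the isomeric pentaenol F3. Sharpless epoxidation with L-(+)-diethyl tartrate gives the (2S,3S)-epoxy alcohol F4. MeAlCl2 bicyclisation (epoxide opened at C4 with both epoxide carbons in ring A, allylsilane termination) gives labda-8(17),12E,14-triene-3β,18-diol F5. Thiocarbonyldiimidazole converts the 1,3-diol into the cyclic thionocarbonate F6. Bu3SnH/AIBN (cleavage to the secondary C3 radical) and then NaOH give labda-8(17),12E,14-trien-18-ol F7. Dess–Martin oxidation returns to 32, which is oxidised to 33 as in step 19.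

Step 20 (fragment union). Risks are acid-induced decay of the triene, wrong facial or endo/exo selectivity, and low conversion at the hindered C8′. The fallback switches to the alkoxyquinone variant of the annulation; it sets out from 15 (with 33) and comes back at 34. (NH4)2Ce(NO3)6 in MeCN/H2O converts 15 into the 12′-methoxy-quinone aldehyde F12. TiCl4/Ti(OiPr)4-promoted (5+2) annulation of this 2-alkoxyquinone with 33 gives the enol methyl ether F13. LiCl in DMF at 100 °C cleaves the vinylogous methyl ester and returns to 34.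

Step 10 (ring contraction). Risks are trans-dimethoxylation of the alkene or attack of the oxidant on the electron-rich arene. The fallback is a Wolff ring contraction; it sets out from 13 and comes back at 15. DDQ in wet dioxane gives 11,12,14-trimethoxyabieta-8,11,13-trien-7-one F8. Detrifluoroacetylative diazo transfer (LiN(SiMe3)2, CF3CO2CH2CF3; then MsN3, Et3N) gives the 6-diazo-7-ketone F9. Irradiation in MeOH (Wolff rearrangement through the ketene, C8′ migrating to C6′) and NaOMe equilibration give the ring-contracted methyl ester F10. i-Bu2AlH at −78 °C gives the aldehyde F11, and HC(OMe)3/TsOH returns to 15.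

**Further compounds**
F1 | step 18 | (2E)-2-methylhept-2-en-6-yn-1-ol | OC/C(C)=C/CCC#C
F2 | step 18 | (2E,6E)-7-iodo-2,6-dimethylhepta-2,6-dien-1-ol | OC/C(C)=C/CC/C(C)=C/I
F3 | step 18 | (2E,6E,10Z,13E)-2,6,14-trimethyl-10-[(trimethylsilyl)methyl]hexadeca-2,6,10,13,15-pentaen-1-ol | OC/C(C)=C/CC/C(C)=C/CC/C(C[Si](C)(C)C)=C/C/C=C(\C)C=C
F4 | step 18 | [(2S,3S)-2-methyl-3-{(3E,7Z,10E)-3,11-dimethyl-7-[(trimethylsilyl)methyl]trideca-3,7,10,12-tetraen-1-yl}oxiran-2-yl]methanol | OC[C@]1(C)O[C@H]1CC/C(C)=C/CC/C(C[Si](C)(C)C)=C/C/C=C(\C)C=C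
F5 | step 18 | labda-8(17),12E,14-triene-3β,18-diol | C=C1CC[C@@H]2[C@](C)(CC[C@H](O)[C@@]2(C)CO)[C@H]1C/C=C(\C)C=C
F6 | step 18 | cyclic 3β,18-thionocarbonate of labda-8(17),12E,14-triene-3β,18-diol | C=C1CC[C@@H]2[C@](C)(CC[C@@H]3OC(=S)OC[C@@]23C)[C@H]1C/C=C(\C)C=C
F7 | step 18 | labda-8(17),12E,14-trien-18-ol | C=C1CC[C@@H]2[C@](C)(CCC[C@@]2(C)CO)[C@H]1C/C=C(\C)C=C
F8 | step 10 | 11,12,14-trimethoxyabieta-8,11,13-trien-7-one | COc1c(C(C)C)c(OC)c(OC)c2c1C(=O)C[C@H]1C(C)(C)CCC[C@]21C
F9 | step 10 | 6-diazo-11,12,14-trimethoxyabieta-8,11,13-trien-7-one | COc1c(C(C)C)c(OC)c(OC)c2c1C(=O)C(=[N+]=[N-])[C@H]1C(C)(C)CCC[C@]21C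
F10 | step 10 | methyl (4bS,8aS,9R)-1,3,4-trimethoxy-4b,8,8-trimethyl-2-(propan-2-yl)-4b,5,6,7,8,8a-hexahydro-9H-fluorene-9-carboxylate | COc1c(C(C)C)c(OC)c(OC)c2c1[C@H](C(=O)OC)[C@H]1C(C)(C)CCC[C@]21C
F11 | step 10 | (4bS,8aS,9R)-1,3,4-trimethoxy-4b,8,8-trimethyl-2-(propan-2-yl)-4b,5,6,7,8,8a-hexahydro-9H-fluorene-9-carbaldehyde | COc1c(C(C)C)c(OC)c(OC)c2c1[C@H](C=O)[C@H]1C(C)(C)CCC[C@]21C
F12 | step 20 | (4bS,8aS,9R)-3-methoxy-4b,8,8-trimethyl-1,4-dioxo-2-(propan-2-yl)-4,4b,5,6,7,8,8a,9-octahydro-1H-fluorene-9-carbaldehyde | O=C1C(C(C)C)=C(OC)C(=O)C2=C1[C@H](C=O)[C@H]1C(C)(C)CCC[C@]21C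
F13 | step 20 | enol methyl ether of 34 | C=C1CC[C@@H]2[C@](C)(CCC[C@@]2(C)C(=O)O)[C@H]1C/C=C(\C)[C@@H]1C[C@@]23C(=O)[C@]1(C(C)C)C(=O)C(OC)=C2[C@@]1(C)CCCC(C)(C)[C@@H]1[C@H]3C=O
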